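Sunday's flask and Tuesday's flask both begin with pre-initiator, which becomes initiator and then living ends, and living ends take free monomer into chains.

all flasks: pre-initiator 0.41 mM
- noon: free monomer 8.4 mM; temperature 55 °C; run made earlier
- spring: free monomer 31 mM; temperature 66 °C; run made earlier
- Sunday's: free monomer 15 mM; at 50 °C until 80 min, from then on at 70 °C; time 2.5 h
- Tuesday's: free monomer 50 mM; at 50 °C throughout; time 2.5 h

| run | time / min | monomer in chains / % | free monomer / % |
|---|---|---|---|
| noon | 8.00 | 0 | 99.9 |
| noon | 15.0 | 0 | 99.4 |
| noon | 30.0 | 1.0 | 98.2 |
| noon | 60.0 | 3.9 | 96.7 |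
| noon | 120 | 12.3 | 87.9 |
| spring | 4.00 | 0.2 | 100.2 |
| spring | 6.00 | 1.0 | 98.2 |
| spring | 15.0 | 2.2 | 97.5 |
| spring | 25.0 | 6.3 | 93.3 |
| spring | 50.0 | 19.4 | 80.8 |

(standard deviation of a reading: 0.5 percentage points)

- which of the two ends with the higher amount of monomer in chains, in percent of the free monomer charged ("neither" if they lie within 2 percentage points) (Sunday's / Tuesday's / neither)
- monomer in chains at the end, in percent of the free monomer charged, Sunday's
- monomer in chains at the end, in percent of the free monomer charged, Tuesday's

- what was read earlier has a scatter of 0.5 percentage points, one standard deviation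
- steps under discussion: free monomer + living end -> monomer in chains + living end; free monomer + initiator -> living end + monomer in chains; pre-initiator -> initiator; monomer in chains + living end -> free monomer + living end

The puzzle is this: Sunday's holds 15 mM of free monomer against Tuesday's 50 mM and is hot for just 70.0 min of 150 min, yet we expect it to finish ahead.

We replace the curve of ends by its mean. With a steady supply of ends, that mean grows with time t, so the exponent x = −ln(fraction of free monomer not in chains) goes as (t/τ) squared. We assume each end takes a fixed fraction of the free monomer, so the charge drops out of x. The noon run's last reading gives τ = 331 min, and the spring run's gives 108 min. Stretched geometrically in temperature, τ is 552 min at 50 °C. At 70 °C it is 71.5 min, the hot ripening time.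

So Sunday's hot stretch spans more ripening times than Tuesday's whole run, and that clears the puzzle. Adding the two stretches and leaving out ends carried across the change, we reckon 62.4% for Sunday's and 7.12% for Tuesday's.

The forecast also puts Sunday's ahead, but at 50% (33% to 66%), lower than ours, and Tuesday's at 7% (4.5% to 10%), noting that “Depropagation is unresolved”.

The flask puts Sunday's ahead, with 40.0% against 12.2%.

    free monomer + living end → monomer in chains + living end, rate k1*[living end]*[free monomer] (k = 569 L mol⁻¹ h⁻¹, Ea = 64.0 kJ mol⁻¹)
    free monomer + initiator → living end + monomer in chains (k = 274 L mol⁻¹ h⁻¹, Ea = 54.0 kJ mol⁻¹)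
    pre-initiator → initiator (k = 0.233 h⁻¹, Ea = 111 kJ mol⁻¹)
    monomer in chains + living end → free monomer + living end, rate k4*[living end] as long as [monomer in chains] is above zero (k = 1.43 h⁻¹, Ea = 92.0 kJ mol⁻¹)
    (constants at 50 °C)

Tuesday's stands at 12.2% mainly because of the hour of the reading: left until 25.0 h, it gives 94.2%, and that hour accounts for 93% of what is missing. In the neighbour of Sunday's charged with 0.70 mM of pre-initiator, we take τ at 70 °C to shorten to 54.8 min. Keeping the ratio of Sunday's real exponent at the end to its reckoned hot one, we get 58.2%, and that neighbour gives 53.4%.

The earlier runs and the new flask stem from a simulated flask on assumed constants, and the scatter is random.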